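The aryl ester between the ring A carbonyl and O4 of ring B is joined late. The plan rests on making ring B from open-chain pieces. Ring B bears two unlike oxygens (OMe on C2, acylated O on C4), and its C1(CO2Me)–C6(propyl) edge maps onto methyl hex-2-ynoate. One thermal [4+2] cycloaddition of that ynoate to a 1,1-dimethoxy-3-silyloxybutadiene forms C1–C2 and C5–C6 and closes the ring. Loss of one methanol then gives the arene with O2 already methylated and O4 carrying only a labile silyl group. The precursors are the purchased alkynoate and an electron-rich ketene-acetal diene prepared in three steps.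

Key step: step 4

Remark: the target has no stereocentre and no stereogenic double bond, so configuration never has to be controlled. All four starting materials are taken as catalogue items.

Step 1
Reactants: 1 acetyl chloride; 2 1,1-dichloroethene
Product: 4 4,4-dichlorobut-3-en-2-one, via 4,4,4-trichlorobutan-2-one 3 (not isolated)
Conditions: AlCl3 (1.1 equiv), CH2Cl2, 0 °C to rt; ice/aq HCl; then steam distillation
Reagents that add atoms: none
Why: Aliphatic Friedel–Crafts acylation of an alkene, in which the acylium ion should attack the unsubstituted CH2 terminus because the resulting cation is stabilised by two chlorine lone pairs, chloride capture gives 3, and its acidic alpha-hydrogen allows easy E1cB loss of HCl to the conjugated enone without forming any stereocentre.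

Step 2
Reactants: 4 4,4-dichlorobut-3-en-2-one
Product: 6 4,4-dimethoxybut-3-en-2-one, via 4-chloro-4-methoxybut-3-en-2-one 5 (not isolated)
Conditions: NaOMe (2.1 equiv), MeOH, 0 °C to rt; filter; distil under reduced pressure
Reagents that add atoms: sodium methoxide, [Na+].[O-]C
Why: Twofold vinylic nucleophilic substitution by conjugate addition–elimination, since 4 is a vinylogous acid chloride whose chlorides should be displaced one after the other through the enolate of each Michael adduct, and any adduct with a third methoxide should revert to 6 by loss of methanol on distillation.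

Step 3
Reactants: 6 4,4-dimethoxybut-3-en-2-one
Product: 7 1,1-dimethoxy-3-(trimethylsilyloxy)buta-1,3-diene
Conditions: TMSCl (1.5 equiv), Et3N (2 equiv), ZnCl2 (3 mol %), toluene, 40 °C; pentane, filter under Ar; distil under reduced pressure
Reagents that add atoms: chlorotrimethylsilane, C[Si](C)(C)Cl
Why: Soft enolisation and O-silylation of a methyl ketone, in which the CH3 group is the only enolisable position of 6, so ZnCl2-assisted deprotonation by Et3N and capture on oxygen should give a single silyloxydiene, the same reaction type that turns 4-methoxybut-3-en-2-one into its 2-silyloxydiene.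

Step 4
Reactants: 7 1,1-dimethoxy-3-(trimethylsilyloxy)buta-1,3-diene; 8 methyl hex-2-ynoate
Product: 11 methyl 4-hydroxy-2-methoxy-6-propylbenzoate, via gem-dimethoxy cyclohexadiene adduct 9 (not isolated), via methyl 2-methoxy-6-propyl-4-(trimethylsilyloxy)benzoate 10 (not isolated)
Conditions: 7 (2.5 equiv, in two portions), o-xylene, 145 °C, sealed vessel, Ar; then 1 M aq HCl, THF, rt
Reagents that add atoms: none
Why: Normal-electron-demand Diels–Alder reaction followed by aromatisation, in which the three oxygen donors of 7 raise its HOMO and put the largest coefficient on the terminal CH2, which should bond first to the electrophilic beta-carbon (propyl-bearing) of 8 while the ketene-acetal carbon closes onto the alpha-carbon in a concerted but strongly asynchronous transition state. Ring B is closed as a six-membered carbocycle in intermolecular [4+2] mode (four diene carbons plus two alkyne carbons), forming C5–C6 and C1–C2. Adduct 9 is a cyclohexa-1,4-diene with a gem-dimethoxy carbon opposite a CH2 group, so thermal 1,4-elimination of one methanol should give arene 10 irreversibly and leave the second methoxy group as the C2 ether. The closest known reaction type is the cycloaddition–aromatisation of 1,1-dialkoxy-3-silyloxybutadienes with propiolates and alk-2-ynoates to give 6-substituted 4-hydroxy-2-methoxybenzoates. No stereocentre is created, and the only selectivity needed is regiochemical (propyl next to the former CH2, ester next to the former acetal carbon), which the matched polarisation of the two partners secures. Because the liberated methanol partly cleaves the aryl silyl ether and consumes diene, 7 is used in excess and the crude mixture is converged on phenol 11 by mild acid hydrolysis instead of isolating 10.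

Step 5
Reactants: 12 divarinic acid (2,4-dihydroxy-6-propylbenzoic acid)
Product: 13 benzyl 2,4-bis(benzyloxy)-6-propylbenzoate
Conditions: BnBr (3.5 equiv), K2CO3 (4 equiv), DMF, rt to 60 °C
Reagents that add atoms: benzyl bromide, BrCc1ccccc1
Why: Williamson-type SN2 alkylation of the carboxylate and both phenoxides, with the carboxylate reacting first so that the decarboxylation-prone free acid disappears early, and with gentle warming to complete the chelated 2-OH.

Step 6
Reactants: 13 benzyl 2,4-bis(benzyloxy)-6-propylbenzoate
Product: 14 2,4-bis(benzyloxy)-6-propylbenzoic acid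
Conditions: KOH (5 equiv), DMSO/H2O, 90 °C; then cold 1 M aq HCl
Reagents that add atoms: potassium hydroxide, [K+].[OH-]
Why: Saponification of a hindered ester, for which poorly solvated hydroxide in aqueous DMSO should be reactive enough to cleave the di-ortho-substituted benzoate while the aryl benzyl ethers are inert to base and cold acidification avoids decarboxylation.

Step 7
Reactants: 14 2,4-bis(benzyloxy)-6-propylbenzoic acid; 11 methyl 4-hydroxy-2-methoxy-6-propylbenzoate
Product: 16 methyl 4-{[2,4-bis(benzyloxy)-6-propylbenzoyl]oxy}-2-methoxy-6-propylbenzoate, via trifluoroacetic mixed anhydride 15 (not isolated)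
Conditions: (CF3CO)2O (3 equiv), toluene, 0 °C to rt
Reagents that add atoms: none
Why: Esterification through a mixed carboxylic–trifluoroacetic anhydride, in which the electron-rich, di-ortho-substituted aroyl group of 15 should ionise towards an acylium-like species that is little affected by steric hindrance and is captured by the only free hydroxyl of 11, the usual way of joining hindered depside halves.

Step 8
Reactants: 16 methyl 4-{[2,4-bis(benzyloxy)-6-propylbenzoyl]oxy}-2-methoxy-6-propylbenzoate
Product: 17 methyl 4-[(2,4-dihydroxy-6-propylbenzoyl)oxy]-2-methoxy-6-propylbenzoate (CNP0177078.0)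
Conditions: H2 (1 atm), 10% Pd/C, EtOAc, rt
Reagents that add atoms: none
Why: Catalytic hydrogenolysis of benzyl aryl ethers, which should cleave only the two benzylic C–O bonds while the aryl ester, methyl ester and methyl ether stay untouched, the non-nucleophilic solvent preventing alcoholysis of the depside bond.

Compound list
1 | acetyl chloride | CC(=O)Cl | starting material
2 | 1,1-dichloroethene | C=C(Cl)Cl | starting material
3 | 4,4,4-trichlorobutan-2-one | CC(=O)CC(Cl)(Cl)Cl | intermediate
4 | 4,4-dichlorobut-3-en-2-one | CC(=O)C=C(Cl)Cl | intermediate
5 | 4-chloro-4-methoxybut-3-en-2-one (either alkene geometry, both converge on 6) | CC(=O)C=C(Cl)OC | intermediate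
6 | 4,4-dimethoxybut-3-en-2-one | CC(=O)C=C(OC)OC | intermediate
7 | 1,1-dimethoxy-3-(trimethylsilyloxy)buta-1,3-diene | C=C(O[Si](C)(C)C)C=C(OC)OC | intermediate
8 | methyl hex-2-ynoate | CCCC#CC(=O)OC | starting material
9 | methyl 6,6-dimethoxy-2-propyl-4-(trimethylsilyloxy)cyclohexa-1,4-diene-1-carboxylate | CCCC1=C(C(=O)OC)C(OC)(OC)C=C(O[Si](C)(C)C)C1 | intermediate
10 | methyl 2-methoxy-6-propyl-4-(trimethylsilyloxy)benzoate | CCCc1cc(O[Si](C)(C)C)cc(OC)c1C(=O)OC | intermediate
11 | methyl 4-hydroxy-2-methoxy-6-propylbenzoate | CCCc1cc(O)cc(OC)c1C(=O)OC | intermediate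
12 | divarinic acid (2,4-dihydroxy-6-propylbenzoic acid) | CCCc1cc(O)cc(O)c1C(=O)O | starting material
13 | benzyl 2,4-bis(benzyloxy)-6-propylbenzoate | CCCc1cc(OCc2ccccc2)cc(OCc2ccccc2)c1C(=O)OCc1ccccc1 | intermediate
14 | 2,4-bis(benzyloxy)-6-propylbenzoic acid | CCCc1cc(OCc2ccccc2)cc(OCc2ccccc2)c1C(=O)O | intermediate
15 | 2,4-bis(benzyloxy)-6-propylbenzoic trifluoroacetic anhydride | CCCc1cc(OCc2ccccc2)cc(OCc2ccccc2)c1C(=O)OC(=O)C(F)(F)F | intermediate
16 | methyl 4-{[2,4-bis(benzyloxy)-6-propylbenzoyl]oxy}-2-methoxy-6-propylbenzoate | CCCc1cc(OCc2ccccc2)cc(OCc2ccccc2)c1C(=O)Oc1cc(CCC)c(C(=O)OC)c(OC)c1 | intermediate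
17 | methyl 4-[(2,4-dihydroxy-6-propylbenzoyl)oxy]-2-methoxy-6-propylbenzoate | CCCc1cc(O)cc(O)c1C(=O)Oc1cc(CCC)c(C(=O)OC)c(OC)c1 | target

Total step count: 8.
Longest linear sequence: 6 steps (steps 1, 2, 3, 4, 7, 8). Steps 5 and 6 form the short ring A branch.

Steps most likely to fail

1. Step 4. The beta-propyl ynoate is a sluggish dienophile, so thermal decay and methanolysis of the diene may outrun the cycloaddition.
   - The fallback gives up the cycloaddition and takes ring B from the aromatic pool, setting out from 12.
   - Carboxylate-selective methylation (MeI, KHCO3, DMF, rt) should give methyl 2,4-dihydroxy-6-propylbenzoate F1.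
   - One equivalent of BnBr with K2CO3 in acetone should alkylate only the non-chelated 4-OH, giving methyl 4-(benzyloxy)-2-hydroxy-6-propylbenzoate F2.
   - Forcing methylation of the chelated 2-OH (MeI, K2CO3, DMF, 50 °C) should give methyl 4-(benzyloxy)-2-methoxy-6-propylbenzoate F3.
   - Hydrogenolysis (H2, Pd/C, EtOAc) comes back to the route at 11.

2. Step 7. The phenol may be O-trifluoroacetylated, the acylium-like species may acylate an electron-rich benzyloxyarene ring, or the acid medium may remove the ortho benzyl group. Any of these could erode the coupling.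
   - The fallback replaces the acidic one-pot activation by a two-stage, base-mediated acyl transfer, setting out from 14.
   - Oxalyl chloride with catalytic DMF in CH2Cl2 should give 2,4-bis(benzyloxy)-6-propylbenzoyl chloride F4, which is freed of volatiles.
   - F4 is then combined with 11, Et3N and catalytic DMAP in CH2Cl2, coming back to the route at 16.

3. Step 3. Enolisation may be incomplete, or the silyl enol ether and ketene acetal may hydrolyse during filtration and distillation, which would starve the key step of diene.
   - The fallback changes the silyl group and with it the deprotection logic, setting out from 6.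
   - TBSOTf and Et3N in Et2O at 0 °C should give the more robust 3-(tert-butyldimethylsilyloxy)-1,1-dimethoxybuta-1,3-diene F5.
   - Heating F5 with 8 in o-xylene should lead through methyl 4-(tert-butyldimethylsilyloxy)-6,6-dimethoxy-2-propylcyclohexa-1,4-diene-1-carboxylate F6 to methyl 4-(tert-butyldimethylsilyloxy)-2-methoxy-6-propylbenzoate F7, which can be isolated.
   - Tetrabutylammonium fluoride in THF then comes back to the route at 11.

Further compounds
F1 | step 4 | methyl 2,4-dihydroxy-6-propylbenzoate | CCCc1cc(O)cc(O)c1C(=O)OC
F2 | step 4 | methyl 4-(benzyloxy)-2-hydroxy-6-propylbenzoate | CCCc1cc(OCc2ccccc2)cc(O)c1C(=O)OC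
F3 | step 4 | methyl 4-(benzyloxy)-2-methoxy-6-propylbenzoate | CCCc1cc(OCc2ccccc2)cc(OC)c1C(=O)OC
F4 | step 7 | 2,4-bis(benzyloxy)-6-propylbenzoyl chloride | CCCc1cc(OCc2ccccc2)cc(OCc2ccccc2)c1C(=O)Cl
F5 | step 3 | 3-(tert-butyldimethylsilyloxy)-1,1-dimethoxybuta-1,3-diene | C=C(O[Si](C)(C)C(C)(C)C)C=C(OC)OC
F6 | step 3 | methyl 4-(tert-butyldimethylsilyloxy)-6,6-dimethoxy-2-propylcyclohexa-1,4-diene-1-carboxylate | CCCC1=C(C(=O)OC)C(OC)(OC)C=C(O[Si](C)(C)C(C)(C)C)C1
F7 | step 3 | methyl 4-(tert-butyldimethylsilyloxy)-2-methoxy-6-propylbenzoate | CCCc1cc(O[Si](C)(C)C(C)(C)C)cc(OC)c1C(=O)OC
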